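**Retrosynthesis**
1. The C7 secondary alcohol comes from stereoselective reduction of a push-pull cyclopentenone. The C8 tertiary silyl ether is removed last.
2. Ring B (C1–O2–C3=C4 enol ether acylal) is closed late. A C1 acetal and a C3 enol ether are hydrolysed and cyclised to a lactol, which is then acylated.
3. The dienone with its C11 acetate comes from a Babler–Dauben transposition of a tertiary allylic alcohol, followed by an allylic acetal-to-acetate transposition.
4. Ring A is formed first, by Piancatelli rearrangement of 2,5-bis(hydroxymethyl)furan. Lipase resolution and α′-acetalisation then set C8 and C9.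

Assumptions:
- The lipase acylates the (S)-carbinol preferentially.
- Acylation of the lactol gives the natural C1 anomer (OIsov cis to H9) as the major or separable isomer.
- C9 is configurationally stable under the mild conditions used.

**Step 1**
Reactants: 1 2,5-bis(hydroxymethyl)furan (BHMF)
Product: 2 (±)-4-hydroxy-4-(hydroxymethyl)cyclopent-2-en-1-one
Conditions: ZnCl2 (cat.), H2O, 100 °C
Reagents that add atoms: none (water is the solvent; the reaction is an isomerisation, C6H8O3 to C6H8O3, so no atoms are added overall)
Why: The Piancatelli rearrangement (furfuryl cation, water attack at furan C5, 4π-electrocyclisation) builds ring A with the C8 quaternary carbinol and the C10 CH2OH. The water oxygen becomes the C8–OH and the original carbinol OH leaves as water. C8 is the only stereocentre and is formed racemic.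

**Step 2**
Reactants: 2 (±)-cyclopentenone diol; 3 vinyl 3-methylbutanoate
Product: 4 [(1S)-1-hydroxy-4-oxocyclopent-2-en-1-yl]methyl 3-methylbutanoate
Conditions: Burkholderia cepacia lipase (PS-IM), MTBE, 30 °C, about 50% conversion
Reagents that add atoms: vinyl 3-methylbutanoate, C=COC(=O)CC(C)C
Why: Lipase transesterification of the primary alcohol is a kinetic resolution. It installs the C10 isovalerate and leaves C8 as (S), while the tertiary C8–OH is untouched (acetaldehyde is the by-product).

**Step 3**
Reactants: 4 (S)-ester; 5 triethylsilyl triflate; 6 trimethyl orthoformate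
Product: 7 [(1R,5S)-5-(dimethoxymethyl)-4-oxo-1-(triethylsilyloxy)cyclopent-2-en-1-yl]methyl 3-methylbutanoate
Conditions: (a) TESOTf, Et3N, CH2Cl2, −78 °C; (b) HC(OMe)3, TMSOTf (cat.), −78 °C
Reagents that add atoms: triethylsilyl triflate, CC[Si](CC)(CC)OS(=O)(=O)C(F)(F)F; trimethyl orthoformate, COC(OC)OC
Why: TESOTf/Et3N silylates the C8–OH (SiEt3 stays on O8) and forms the silyl dienol ether, which can only enolise toward C9. A Mukaiyama-type acetalisation with the dimethoxycarbenium ion (CH(OMe)2 added at C9) then follows. The electrophile attacks the face syn to the smaller C8–OSiEt3 and anti to the C8–CH2O-isovalerate, which puts C1 cis to O8 as in the target.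

**Step 4**
Reactants: 7 acetal enone; 8 2-bromo-3,3-diethoxyprop-1-ene
Product: 9 tertiary allylic alcohol (diethoxypropenyl adduct at C5, C5 epimer mixture)
Conditions: 8, t-BuLi, Et2O, −78 °C; CeCl3, THF; then add 7, −78 °C
Reagents that add atoms: 2-bromo-3,3-diethoxyprop-1-ene, C=C(Br)C(OCC)OCC
Why: Organocerium 1,2-addition (Imamoto) is chemoselective for the ketone over the ester and the enone C=C. It adds the C(=CH2)CH(OEt)2 unit (the C4/C3/C11 fragment; Br is lost). The new C5 stereocentre is irrelevant because it becomes sp2 in the next step.

**Step 5**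
Reactants: 9 allylic alcohol
Product: 10 dienone (C5=C6, C7=O)
Conditions: PCC, NaOAc, 4 Å MS, CH2Cl2, rt
Reagents that add atoms: none (Cr is not retained)
Why: The Babler–Dauben oxidative 1,3-transposition ([3,3] chromate shift, then oxidation) moves the oxygen from C5 to C7. This erases the C5 stereocentre and leaves C8 and C9 untouched.

**Step 6**
Reactants: 10 dienone; 11 acetic acid
Product: 12 push-pull dienone with C11–OAc and a C3 ethyl enol ether
Conditions: AcOH, PPTS (cat.), 30 °C
Reagents that add atoms: acetic acid, CC(=O)O
Why: Acid ionises the allylic diethyl acetal to an oxocarbenium/allyl cation. Acetate traps it at the CH2 terminus (allylic acetal transposition, EtOH lost), giving C11–OAc and the C3 ethyl enol ether, driven by the push-pull chromophore.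

**Step 7**
Reactants: 12 enol ether acetal
Product: 13 bicyclic lactol (ring B closed, C1–OH as an anomeric mixture)
Conditions: 2 M HCl, THF/H2O (4:1), 0 °C → rt
Reagents that add atoms: water, O
Why: Hydrolysis releases the C1 aldehyde (from the dimethyl acetal) and the C3 vinylogous-acid enol (from the ethyl enol ether). The enol oxygen closes onto C1 by hemiacetalisation, forming ring B and the cyclic enol ether. C9 is unchanged, and the C1 anomers equilibrate.

**Step 8**
Reactants: 13 lactol; 14 isovaleric anhydride
Product: 15 1-O-isovaleryl acylal dienone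
Conditions: (iPrCH2CO)2O, pyridine, DMAP (cat.), CH2Cl2, 0 °C
Reagents that add atoms: isovaleric anhydride, CC(C)CC(=O)OC(=O)CC(C)C
Why: Anomeric O-acylation is chemoselective because the hemiacetal OH is far more reactive than anything else present, and the C8 oxygen is silylated. C1 is set under anomeric control, with the isomer cis to H9 favoured or separated.

**Step 9**
Reactants: 15 acylal dienone
Product: 16 C7 alcohol (C8–OTES)
Conditions: NaBH4, CeCl3·7H2O, EtOH/CH2Cl2, −40 °C
Reagents that add atoms: none (hydride adds hydrogen only)
Why: Luche 1,2-reduction of the C7 ketone; hydride enters from the face bearing the smaller OSiEt3 and anti to the C10 CH2O-isovalerate. This gives 7-OH trans to O8 and cis to C10, as in the target.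

**Step 10**
Reactants: 16 TES-protected diol
Product: 17 target
Conditions: HF·pyridine, pyridine, THF, 0 °C → rt
Reagents that add atoms: none (the silyl group leaves as Et3SiF)
Why: Buffered fluoride removes the tertiary silyl ether and leaves the acylal, the enol ether and the esters intact. No stereocentre is touched.

**Compound list**
1 | 2,5-bis(hydroxymethyl)furan | OCc1ccc(CO)o1 | starting material
2 | (±)-4-hydroxy-4-(hydroxymethyl)cyclopent-2-en-1-one | O=C1C=CC(O)(CO)C1 | intermediate
3 | vinyl 3-methylbutanoate | C=COC(=O)CC(C)C | starting material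
4 | [(1S)-1-hydroxy-4-oxocyclopent-2-en-1-yl]methyl 3-methylbutanoate | O=C1C=C[C@](O)(COC(=O)CC(C)C)C1 | intermediate
5 | triethylsilyl triflate | CC[Si](CC)(CC)OS(=O)(=O)C(F)(F)F | starting material
6 | trimethyl orthoformate | COC(OC)OC | starting material
7 | [(1R,5S)-5-(dimethoxymethyl)-4-oxo-1-(triethylsilyloxy)cyclopent-2-en-1-yl]methyl 3-methylbutanoate | COC(OC)[C@H]1C(=O)C=C[C@]1(O[Si](CC)(CC)CC)COC(=O)CC(C)C | intermediate
8 | 2-bromo-3,3-diethoxyprop-1-ene | C=C(Br)C(OCC)OCC | starting material
9 | tertiary allylic alcohol (4-(3,3-diethoxyprop-1-en-2-yl)-4-hydroxy analogue of 7; C8 and C9 as in 7, C5 epimer mixture) | COC(OC)[C@H]1C(O)(C(=C)C(OCC)OCC)C=C[C@]1(O[Si](CC)(CC)CC)COC(=O)CC(C)C | intermediate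
10 | dienone (4-(3,3-diethoxyprop-1-en-2-yl)-5-(dimethoxymethyl)-2-oxocyclopent-3-en-1-yl analogue) | COC(OC)[C@H]1C(C(=C)C(OCC)OCC)=CC(=O)[C@]1(O[Si](CC)(CC)CC)COC(=O)CC(C)C | intermediate
11 | acetic acid | CC(=O)O | starting material
12 | push-pull dienone, C11–OAc and C3–OEt enol ether | COC(OC)[C@H]1C(C(COC(C)=O)=COCC)=CC(=O)[C@]1(O[Si](CC)(CC)CC)COC(=O)CC(C)C | intermediate
13 | bicyclic lactol (1-hydroxy-cyclopenta[c]pyran-6-one; C1 anomeric mixture) | OC1OC=C(COC(C)=O)C2=CC(=O)[C@](O[Si](CC)(CC)CC)(COC(=O)CC(C)C)[C@@H]12 | intermediate
14 | isovaleric anhydride | CC(C)CC(=O)OC(=O)CC(C)C | starting material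
15 | 1-O-isovaleryl acylal dienone | CC(C)CC(=O)O[C@@H]1OC=C(COC(C)=O)C2=CC(=O)[C@](O[Si](CC)(CC)CC)(COC(=O)CC(C)C)[C@@H]12 | intermediate
16 | C7-alcohol, C8–OTES | CC(C)CC(=O)O[C@@H]1OC=C(COC(C)=O)C2=C[C@H](O)[C@](O[Si](CC)(CC)CC)(COC(=O)CC(C)C)[C@@H]12 | intermediate
17 | target | CC(=O)OCC1=CO[C@@H](OC(=O)CC(C)C)[C@H]2C1=C[C@H](O)[C@]2(O)COC(=O)CC(C)C | target

**Totals**
Total steps: 10. Longest linear sequence: 10, from BHMF.

**Three steps most likely to fail**
1. **Step 5 (Babler–Dauben transposition).** The tertiary alcohol is allylic on two sides, through C6=C7 and through C4=CH2, so transposition could go toward C11 instead of C7, and the acetals may not tolerate PCC. Fallback, which changes the approach: replace the transposition by a regio-defined sequence on 7. This is nucleophilic epoxidation (t-BuOOH, DBU), Pd(0) isomerisation to the cyclopentane-1,3-dione, selective C5 enol triflation and Stille coupling with a 2-stannyl-3,3-diethoxypropene, which gives dienone 10 directly.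
2. **Step 3 (C9 α′-acetalisation).** The facial selectivity and the stability of the silyl cyclopentadienyl ether are uncertain, and the wrong face would give C1 trans to O8. Fallback, which changes the approach: drop intermolecular facial control and tether the new carbon from O8. Make the bromomethyldimethylsilyl ether of the C8–OH and the C9=C5 silyl enol ether of 4, then run a Stork–Nishiyama radical cyclisation (Bu3SnH, AIBN). This forms the C9–CH2 bond on the same face as O8, so C1 is cis to O8 by construction. Tamao–Fleming oxidation then gives the C9–CH2OH, and oxidation to the aldehyde and acetalisation give the C1 dimethyl acetal. The C5 ketone is regenerated, and the route continues from Step 4.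
3. **Step 7 (ring B closure to the lactol, then the Step 8 acylal).** The β-silyloxy aldehyde can undergo retro-aldol or elimination, C9 is acidic, and the open-chain vinylogous acid can O-acylate instead of the lactol. Fallback, which changes the approach: close ring B as the cyclic methyl acetal (TsOH, MeOH on 12), then convert the C1 methoxy acetal to the isovalerate acylal by exchange with isovaleric anhydride and TMSOTf, which avoids handling the free lactol.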